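**Plan**

1. Indane numbering: C1–C3 five-membered ring (C2 = CMe2), C3a, C4 (CH2OAc), C5 (CH2CH2Cl), C6 (CH2O2CPr), C7 (H), C7a. The retrosynthesis cuts, in this order: the butanoate and acetate C–O bonds; the C–Cl bonds, back to a temporary six-membered lactone (C4 carbonyl, C5 CH2CH2O); the CH2–CH2 bond of the C5 arm; the C3–C3a aryl–CH2 bond of the cyclopentane; the aryl–Br bond; the aryl–neopentyl bond. This leads back to dimethyl 2-methylisophthalate.
2. Forward: the benzene ring is bought. Neopentyl and then bromine are put on; the two free ring positions of the symmetric neopentyl diester are equivalent, so the bromination site is unambiguous. The five-membered ring is closed by palladium-catalysed C(sp3)–H arylation. Only then are the two carboxyl carbons told apart (steric saponification, then the temporary lactone), and the lactone is opened to the chloroethyl arm.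
3. Enabling feature: the quaternary C2 with its gem-dimethyl pair. In the open precursor it is the tert-butyl end of a neopentyl group on C7a. Its three equivalent CH3 groups lie within reach of the brominated carbon C3a (six-membered palladacycle) and have no β-hydrogen, so one CH3 becomes C3 and the other two remain as the gem-dimethyl pair.
4. Stereochemistry: the target has no stereocentre (C2 carries two identical methyl groups), so nothing has to be set or protected.

Key step: step 4

Remark: compounds 1 and 3 are taken as purchasable; the ester oxidation level is carried through the key step because methyl esters survive its conditions, whereas benzylic esters and an alkyl chloride may not.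

**Route**

Step 1
Reactants: 1 dimethyl 2-methylisophthalate
Product: 2 dimethyl 5-bromo-2-methylisophthalate
Conditions: N-bromosuccinimide (1.05 equiv), conc. H2SO4, 20–40 °C
Reagents that add atoms: N-bromosuccinimide, O=C1CCC(=O)N1Br
Why: Electrophilic aromatic bromination in strong acid should go to C5, which is para to the methyl group and meta to both esters, so all three substituents direct to the same carbon.

Step 2
Reactants: 2 dimethyl 5-bromo-2-methylisophthalate; 3 neopentylmagnesium chloride (Me3CCH2MgCl)
Product: 4 dimethyl 2-methyl-5-neopentylisophthalate
Conditions: 3, ZnCl2 (1.1 equiv per 3), THF, 0 → 20 °C; then 2, PdCl2(dppf) (3 mol %), THF, 60 °C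
Reagents that add atoms: none
Why: Negishi cross-coupling, in which the neopentylzinc chloride made in the flask from 3 and ZnCl2 has no β-hydrogen, leaves the esters alone and should couple cleanly at the unhindered C–Br bond.

Step 3
Reactants: 4 dimethyl 2-methyl-5-neopentylisophthalate
Product: 5 dimethyl 4-bromo-2-methyl-5-neopentylisophthalate
Conditions: dibromoisocyanuric acid (0.55 equiv), conc. H2SO4, 20 °C
Reagents that add atoms: dibromoisocyanuric acid, O=C1NC(=O)N(Br)C(=O)N1Br
Why: Electrophilic aromatic bromination with a strongly electrophilic bromine source, of the kind that brominates doubly deactivated toluenes, can give only 5 on monobromination because the two free ring positions of mirror-symmetric 4 are equivalent, and the first bromine deactivates the ring against a second.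

Step 4
Reactants: 5 dimethyl 4-bromo-2-methyl-5-neopentylisophthalate
Product: 6 dimethyl 2,2,5-trimethylindane-4,6-dicarboxylate
Conditions: Pd(OAc)2 (5 mol %), PCy3·HBF4 (10 mol %), Cs2CO3 (1.3 equiv), t-BuCO2H (30 mol %), mesitylene, 140 °C
Reagents that add atoms: none
Why: Zerovalent palladium should add oxidatively into the C–Br bond (activated by the ortho ester); bromide–pivalate exchange and concerted metalation–deprotonation of one of the three equivalent methyl C–H bonds of the neopentyl group then give a six-membered palladacycle of divalent palladium, and C(sp2)–C(sp3) reductive elimination forms the C3–C3a bond. The closest known reaction type is the palladium-catalysed intramolecular C(sp3)–H arylation of ortho-halo tert-alkyl and neopentyl arenes to benzocyclobutenes and 2,2-disubstituted indanes, here applied to an ester-bearing member of the same substrate class. The five-membered carbocycle closes by reductive elimination from the six-membered palladacycle, the aryl carbon and the former methyl carbon being joined as palladium leaves. No stereocentre arises, because C2 keeps two identical methyl groups. The step needs methyl C–H over the other C–H bonds, and the substrate secures this: the benzylic CH2 would require a four-membered palladacycle, the arene methyl is meta to palladium and out of reach, the ester holds its OCH3 turned away from the metal in the Z conformation, and the quaternary carbon leaves the alkylpalladium without a β-hydrogen to eliminate.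

Step 5
Reactants: 6 dimethyl 2,2,5-trimethylindane-4,6-dicarboxylate
Product: 7 4-(methoxycarbonyl)-2,2,5-trimethylindane-6-carboxylic acid
Conditions: LiOH·H2O (1.3 equiv), THF/MeOH/H2O, 40 °C; then aq. HCl
Reagents that add atoms: lithium hydroxide, [Li+].[OH-]
Why: Sterically controlled saponification (BAc2), in which the C6 ester with one ortho hydrogen should be attacked by hydroxide while the C4 ester, flanked by the C5 methyl and the ring CH2 (C3), resists addition.

Step 6
Reactants: 7 4-(methoxycarbonyl)-2,2,5-trimethylindane-6-carboxylic acid
Product: 10 lactone acid of the indane series (six-membered lactone C4–C(=O)–O–CH2–CH2–C5; CO2H on C6), via dilithium benzylic carbanion carboxylate 8 (not isolated), via dilithium alkoxide carboxylate 9 (not isolated)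
Conditions: LiN(CHMe2)2 (2.3 equiv), THF, −78 °C; CH2O (gas, from cracked paraformaldehyde), −78 → 20 °C; aq. HCl, 0 °C
Reagents that add atoms: formaldehyde, C=O
Why: Lateral (benzylic) lithiation of an ortho-toluate dianion and hydroxymethylation with formaldehyde, the C5 methyl between carboxylate and ester being the most acidic site, should give alkoxide 9, which on warming can lactonise only onto the C4 ester because the C6 carboxylate is not electrophilic.

Step 7
Reactants: 10 lactone acid
Product: 11 hydroxymethyl lactone (same lactone; CH2OH on C6)
Conditions: BH3·THF (2 equiv), THF, 0 → 20 °C; then H2O, aq. NaHCO3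
Reagents that add atoms: none
Why: Chemoselective borane reduction, since BH3 reduces a free carboxylic acid through its acyloxyborane far faster than an aryl lactone.

Step 8
Reactants: 11 hydroxymethyl lactone
Product: 13 5-(2-chloroethyl)-6-(chloromethyl)-2,2-dimethylindane-4-carbonyl chloride, via chloromethyl lactone 12 (not isolated)
Conditions: SOCl2 (neat, excess), ZnCl2 (10 mol %), 20 °C then reflux (76 °C); evaporate, use crude
Reagents that add atoms: thionyl chloride, O=S(Cl)Cl
Why: The benzylic alcohol should give the benzylic chloride through its chlorosulfite, and ZnCl2-assisted chloride attack at the O–CH2 carbon of the lactone (SN2, the known conversion of lactones into ω-chloroacyl chlorides) should then give the chloroethyl arm and the aroyl chloride, no arene solvent being present that could be benzylated.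

Step 9
Reactants: 13 5-(2-chloroethyl)-6-(chloromethyl)-2,2-dimethylindane-4-carbonyl chloride
Product: 14 [5-(2-chloroethyl)-6-(chloromethyl)-2,2-dimethylindan-4-yl]methanol
Conditions: NaBH4 (2 equiv), THF, 0 → 20 °C; aq. NH4Cl
Reagents that add atoms: none
Why: Borohydride reduction of an acyl chloride to the primary alcohol, the acyl chloride being far more electrophilic than the benzylic and alkyl chlorides, which NaBH4 in THF should leave untouched at this temperature.

Step 10
Reactants: 14 [5-(2-chloroethyl)-6-(chloromethyl)-2,2-dimethylindan-4-yl]methanol
Product: 15 [5-(2-chloroethyl)-6-(chloromethyl)-2,2-dimethylindan-4-yl]methyl acetate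
Conditions: Ac2O (1.5 equiv), Et3N, DMAP (5 mol %), CH2Cl2, 0 °C
Reagents that add atoms: acetic anhydride, CC(=O)OC(C)=O
Why: DMAP-catalysed O-acetylation of a primary benzylic alcohol is fast at 0 °C, so the benzylic chloride should not be quaternised and the alcohol has no time to cyclise onto the chloroethyl arm.

Step 11
Reactants: 15 [5-(2-chloroethyl)-6-(chloromethyl)-2,2-dimethylindan-4-yl]methyl acetate
Product: 16 [4-(acetoxymethyl)-5-(2-chloroethyl)-2,2-dimethylindan-6-yl]methyl butanoate (CNP0321917.0)
Conditions: NaO2CCH2CH2CH3 (sodium butanoate, 1.5 equiv), DMF, 45 °C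
Reagents that add atoms: sodium butanoate, CCCC(=O)[O-].[Na+]
Why: SN2 displacement by carboxylate, in which the benzylic chloride should react much faster than the unactivated primary alkyl chloride while the acetate is inert to the weakly basic butanoate.

**Compound list**

1 | dimethyl 2-methylisophthalate | COC(=O)c1cccc(C(=O)OC)c1C | starting material
2 | dimethyl 5-bromo-2-methylisophthalate | COC(=O)c1cc(Br)cc(C(=O)OC)c1C | intermediate
3 | neopentylmagnesium chloride | CC(C)(C)C[Mg]Cl | starting material
4 | dimethyl 2-methyl-5-neopentylisophthalate | COC(=O)c1cc(CC(C)(C)C)cc(C(=O)OC)c1C | intermediate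
5 | dimethyl 4-bromo-2-methyl-5-neopentylisophthalate | COC(=O)c1cc(CC(C)(C)C)c(Br)c(C(=O)OC)c1C | intermediate
6 | dimethyl 2,2,5-trimethylindane-4,6-dicarboxylate | COC(=O)c1cc2CC(C)(C)Cc2c(C(=O)OC)c1C | intermediate
7 | 4-(methoxycarbonyl)-2,2,5-trimethylindane-6-carboxylic acid | OC(=O)c1cc2CC(C)(C)Cc2c(C(=O)OC)c1C | intermediate
8 | dilithium benzylic carbanion carboxylate of 7 (not isolated) | [Li+].[Li+].[O-]C(=O)c1cc2CC(C)(C)Cc2c(C(=O)OC)c1[CH2-] | intermediate
9 | dilithium alkoxide carboxylate, C5 arm CH2CH2OLi (not isolated) | [Li+].[Li+].[O-]C(=O)c1cc2CC(C)(C)Cc2c(C(=O)OC)c1CC[O-] | intermediate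
10 | lactone acid: 2,2-dimethylindane with lactone C4–C(=O)–O–CH2–CH2–C5 and CO2H on C6 | OC(=O)c1cc2CC(C)(C)Cc2c2C(=O)OCCc12 | intermediate
11 | hydroxymethyl lactone: same lactone, CH2OH on C6 | OCc1cc2CC(C)(C)Cc2c2C(=O)OCCc12 | intermediate
12 | chloromethyl lactone: same lactone, CH2Cl on C6 (not isolated) | ClCc1cc2CC(C)(C)Cc2c2C(=O)OCCc12 | intermediate
13 | 5-(2-chloroethyl)-6-(chloromethyl)-2,2-dimethylindane-4-carbonyl chloride | ClCc1cc2CC(C)(C)Cc2c(C(Cl)=O)c1CCCl | intermediate
14 | [5-(2-chloroethyl)-6-(chloromethyl)-2,2-dimethylindan-4-yl]methanol | ClCc1cc2CC(C)(C)Cc2c(CO)c1CCCl | intermediate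
15 | [5-(2-chloroethyl)-6-(chloromethyl)-2,2-dimethylindan-4-yl]methyl acetate | ClCc1cc2CC(C)(C)Cc2c(COC(C)=O)c1CCCl | intermediate
16 | [4-(acetoxymethyl)-5-(2-chloroethyl)-2,2-dimethylindan-6-yl]methyl butanoate (CNP0321917.0) | CCCC(=O)OCc1cc2CC(C)(C)Cc2c(COC(C)=O)c1CCCl | target

Total step count: 11. Longest linear sequence: 11 steps (1 → 16).

**Steps most likely to fail**

Step 8. The hindered aryl lactone may open only sluggishly under hot Lewis-acidic thionyl chloride, and the forcing conditions may cause Friedel–Crafts side reactions of the benzylic chloride or loss of hydrogen chloride from the chloroethyl arm. The fallback sets out from 11 and avoids Lewis-acid chemistry. The lactone would be opened with NaOH (1.0 equiv, aq. THF) to the sodium hydroxy carboxylate F1 (not isolated). F1 would be methylated at the carboxylate with MeI in DMF to the methyl ester diol F2. Both hydroxyls would be mesylated at once (MeSO2Cl, Et3N, CH2Cl2, −20 °C) to the bis-mesylate F3, so that neither can cyclise onto the other, and displaced with LiCl in DMF to the dichloro ester F4. Reduction of the hindered ester with (Me2CHCH2)2AlH in CH2Cl2 at −78 → 0 °C would then give 14, where the route is rejoined.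

Step 3. Electrophilic substitution at a ring position that is ortho and para to ester groups and flanked by the neopentyl group may be too slow, and long exposure to sulfuric acid may cleave the esters. The fallback sets out from 4 and uses the stronger nitronium electrophile at the same, only free kind of ring position. Nitration (HNO3, H2SO4, 0 °C) would give the nitro diester F5. Hydrogenation (H2, palladium on carbon, EtOAc) would give the aniline F6. Sandmeyer bromination (t-BuONO, CuBr2, MeCN, 60 °C) through the diazonium salt F7 would give 5, where the route is rejoined.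

Step 6. Deprotonation may occur in part at the ring CH2 next to the C4 ester, and lactonisation in the flask may stay incomplete, so that acidic work-up closes the ring onto the C6 carboxyl instead. The fallback sets out from 7 and removes the competing carboxyl before the side chain is built. Reduction with BH3·THF would give the hydroxymethyl ester F8. LiN(CHMe2)2 (2.3 equiv, THF, −78 °C) would give the alkoxide benzylic dianion F9, and formaldehyde the dialkoxide F10. The homobenzylic alkoxide of F10 can lactonise only onto the one remaining ester, which would give 11 directly; compound 10 is bypassed and the route is rejoined at 11.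

**Further compounds**

F1 | step 8 | sodium 5-(2-hydroxyethyl)-6-(hydroxymethyl)-2,2-dimethylindane-4-carboxylate | [Na+].OCc1cc2CC(C)(C)Cc2c(C(=O)[O-])c1CCO
F2 | step 8 | methyl 5-(2-hydroxyethyl)-6-(hydroxymethyl)-2,2-dimethylindane-4-carboxylate | OCc1cc2CC(C)(C)Cc2c(C(=O)OC)c1CCO
F3 | step 8 | methyl 5-[2-(methylsulfonyloxy)ethyl]-6-[(methylsulfonyloxy)methyl]-2,2-dimethylindane-4-carboxylate | CS(=O)(=O)OCc1cc2CC(C)(C)Cc2c(C(=O)OC)c1CCOS(C)(=O)=O
F4 | step 8 | methyl 5-(2-chloroethyl)-6-(chloromethyl)-2,2-dimethylindane-4-carboxylate | ClCc1cc2CC(C)(C)Cc2c(C(=O)OC)c1CCCl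
F5 | step 3 | dimethyl 2-methyl-5-neopentyl-4-nitroisophthalate | COC(=O)c1cc(CC(C)(C)C)c([N+](=O)[O-])c(C(=O)OC)c1C
F6 | step 3 | dimethyl 4-amino-2-methyl-5-neopentylisophthalate | COC(=O)c1cc(CC(C)(C)C)c(N)c(C(=O)OC)c1C
F7 | step 3 | 2,6-bis(methoxycarbonyl)-3-methyl-6-neopentyl-type arenediazonium bromide (diazonium on the former C4 of 4) | COC(=O)c1cc(CC(C)(C)C)c([N+]#N)c(C(=O)OC)c1C.[Br-]
F8 | step 6 | methyl 6-(hydroxymethyl)-2,2,5-trimethylindane-4-carboxylate | OCc1cc2CC(C)(C)Cc2c(C(=O)OC)c1C
F9 | step 6 | dilithium alkoxide benzylic carbanion of F8 | [Li+].[Li+].[O-]Cc1cc2CC(C)(C)Cc2c(C(=O)OC)c1[CH2-]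
F10 | step 6 | dilithium dialkoxide, C5 arm CH2CH2OLi and C6 CH2OLi | [Li+].[Li+].[O-]Cc1cc2CC(C)(C)Cc2c(C(=O)OC)c1CC[O-]
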